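**Plan**

Cuts (C1 = enoic acid carbon, C14 = saturated acid carbon, C13' = hydroxymethyl carbon): C2=C3 (olefination of a C3 methyl ketone), both C–O bonds of the C4–C5 oxirane, C5–C6 (sp2–sp3 coupling), C8–C9 (sp3–sp3 coupling), C12–C13 (vinyl anion plus aldehyde) and, as the central move, C13–H together with C13'–O.
Enabling feature: C13 is a CH bearing two one-carbon oxygenated arms (C13'H2OH and C14O2H) directly beside the C12 carbinol, so C12–C13(–C13')–C14 is a 2-methylene-1,3-diol to which H and OH have been added. An Si–H group hung on O12 reaches C13=C13' and closes a five-membered O12–Si–C13'–C13–C12 ring, which copies the C12 configuration onto C13.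
Forward order: C6–C8 block plus C9–C12 Grignard reagent, ozonolysis, C13/C13'/C14 vinyllithium, enone, carbinol, silyl ether, temporary oxasilacyclopentane (first ring, opened again by oxidation). Then C3–C5 is added by B-alkyl coupling at C6, the oxirane (the only ring of the target) is made, C1–C2 come from olefination, C14 is raised to the acid, and one fluoride deprotection finishes.
Stereochemistry: C7 is bought; C12 comes from a CBS reduction; C13 from C12 through the tether. C4 and C5 come from a sacrificial C3 carbinol (transfer hydrogenation) by hydroxyl-directed epoxidation of a 4Z alkene whose geometry is fixed by trans-hydroalumination; 2E comes from the olefination.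

Key step: step 9

Remark: the descriptors 4S,5R place C3 and C6 cis on the oxirane, so the epoxide is derived from a 4Z and not a 4E alkene. Locants C1–C14 and C13' below are those of the target.

**Step 1**
Reactants: 1 (R)-3-bromo-2-methylpropan-1-ol
Product: 2 (R)-3-bromo-2-methylpropyl trifluoromethanesulfonate
Conditions: Tf2O, 2,6-lutidine, CH2Cl2, −78 °C to −30 °C; cold aqueous wash, used crude
Reagents that add atoms: triflic anhydride, FC(F)(F)S(=O)(=O)OS(=O)(=O)C(F)(F)F
Why: Sulfonylation of a primary alcohol with triflic anhydride and a hindered base is fast at low temperature, leaves the purchased C7 centre untouched and turns C8 into a far better electrophile than the C6 bromide that has to be kept.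

**Step 2**
Reactants: 2 (R)-3-bromo-2-methylpropyl trifluoromethanesulfonate; 3 5-bromopent-1-ene
Product: 5 (R)-8-bromo-7-methyloct-1-ene, via pent-4-enylmagnesium bromide 4 (not isolated)
Conditions: 3, Mg, THF, rt to 40 °C; then 2, Li2CuCl4 (5 mol %), THF/Et2O, −78 °C to −20 °C
Reagents that add atoms: magnesium, [Mg]
Why: Copper-catalysed cross-coupling of a Grignard reagent with a primary alkyl triflate forms C8–C9 already below −20 °C, where the β-branched primary bromide at C6 is still inert, and no bond to C7 is touched.

**Step 3**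
Reactants: 5 (R)-8-bromo-7-methyloct-1-ene
Product: 7 (R)-7-bromo-6-methylheptanal, via ozonide 6 (not isolated)
Conditions: O3, CH2Cl2, −78 °C; then PPh3, −78 °C to rt
Reagents that add atoms: ozone, [O-][O+]=O
Why: Ozonolysis with reductive work-up cleaves the only alkene to the C12 aldehyde, and the hindered alkyl bromide is inert to ozone and to PPh3 at these temperatures.

**Step 4**
Reactants: 8 2-bromoprop-2-en-1-ol
Product: 9 1-{[(2-bromoprop-2-en-1-yl)oxy]methyl}-4-methoxybenzene (2-bromoallyl PMB ether)
Conditions: NaH, PMBCl, n-Bu4NI (cat.), THF, 0 °C to rt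
Reagents that add atoms: 4-methoxybenzyl chloride, COc1ccc(CCl)cc1
Why: Williamson ether synthesis, in which the sodium alkoxide of the allylic alcohol displaces chloride from the benzylic halide while the vinylic C–Br bond does not react.

**Step 5**
Reactants: 9 2-bromoallyl PMB ether; 7 (R)-7-bromo-6-methylheptanal
Product: 11 (3RS,8R)-9-bromo-2-{[(4-methoxybenzyl)oxy]methyl}-8-methylnon-1-en-3-ol (C12 epimers), via 2-lithioallyl PMB ether 10 (not isolated)
Conditions: 9, t-BuLi (2.0 equiv), Et2O, −78 °C; then 7, −78 °C; H2O
Reagents that add atoms: tert-butyllithium, [Li]C(C)(C)C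
Why: Bromine–lithium exchange with two equivalents of t-BuLi gives a 2-lithioallyl ether that resists β-elimination at −78 °C and adds 1,2 to the aldehyde (C12–C13 bond) much faster than it displaces the alkyl bromide; C12 is formed unselectively, which is harmless because the next step erases it.

**Step 6**
Reactants: 11 allylic alcohol (C12 epimers)
Product: 12 (R)-9-bromo-2-{[(4-methoxybenzyl)oxy]methyl}-8-methylnon-1-en-3-one
Conditions: Dess–Martin periodinane, CH2Cl2, 0 °C to rt; used promptly
Reagents that add atoms: none
Why: Dess–Martin oxidation converts the secondary allylic alcohol into the 2-substituted enone under neutral, non-nucleophilic conditions, so the Michael-acceptor product, the bromide and the PMB ether persist.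

**Step 7**
Reactants: 12 enone
Product: 13 (3R,8R)-9-bromo-2-{[(4-methoxybenzyl)oxy]methyl}-8-methylnon-1-en-3-ol (12R,7R)
Conditions: (S)-2-methyl-CBS-oxazaborolidine (0.15 equiv), catecholborane (1.5 equiv), toluene, −78 °C; then H2O
Reagents that add atoms: none
Why: Corey–Bakshi–Shibata reduction, in which the ketone binds to the (S)-oxazaborolidine–borane complex with the branched alkenyl group as the large and the C11 methylene chain as the small substituent, so hydride reaches the face that gives 12R, and catecholborane at −78 °C neither hydroborates the alkene nor reduces it in the 1,4 sense.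

**Step 8**
Reactants: 13 (3R,8R)-allylic alcohol; 14 1,1,3,3-tetramethyldisilazane
Product: 15 {[(3R,8R)-9-bromo-2-{[(4-methoxybenzyl)oxy]methyl}-8-methylnon-1-en-3-yl]oxy}dimethylsilane (O12–SiMe2H ether)
Conditions: 14 (1.0 equiv), neat, rt to 40 °C; volatiles removed in vacuo
Reagents that add atoms: none
Why: Silylation of the alcohol with the disilazane releases only ammonia, needs no acid or base and therefore installs the O–SiMe2H tether without touching Si–H, the alkene or C12.

**Step 9**
Reactants: 15 O12–SiMe2H ether
Product: 16 (4S,5R)-5-[(5R)-6-bromo-5-methylhexyl]-4-{[(4-methoxybenzyl)oxy]methyl}-2,2-dimethyl-1,2-oxasilolane (cis-4,5)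
Conditions: H2PtCl6·6H2O (0.5 mol %, added as THF solution), hexane (0.05 M), 60 °C
Reagents that add atoms: none
Why: Platinum generated from H2PtCl6 inserts into the Si–H bond of 15, the tethered C13=C13' alkene coordinates, hydride migrates to C13 and reductive elimination joins C13' to silicon. The closest known reaction type is the platinum-catalysed intramolecular hydrosilylation of dimethylsilyl ethers of 2-substituted allylic alcohols, used with Tamao oxidation as a route to syn 2-substituted 1,3-diols. The ring (O12, Si, C13', C13, C12) closes in the 5-endo-trig mode, since the two-atom O–Si link lets silicon reach only the terminal carbon and the 4-exo alternative would be a strained oxasiletane. The single new stereocentre C13 is controlled by C12: with O12 tied to the metal-bearing face, A(1,2) strain against the CH2OPMB arm places the small C12–H and not the C11 chain beside that arm, so hydride is delivered to the face that leaves C11 and C14 cis on the ring. The step needs regioselectivity, secured by the tether length, facial selectivity, secured by the branched C14 arm on the alkene and the enantiopurity of C12, and chemoselectivity, secured by the absence of any other alkene and by dilution against intermolecular addition, while bromide and PMB ether are inert to the catalyst. The cis ring corresponds to 12R,13R of the target once C13'–Si becomes C13'–OH and the C14 arm becomes the acid.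

**Step 10**
Reactants: 16 cis-oxasilolane
Product: 17 (2S,3R,8R)-9-bromo-2-{[(4-methoxybenzyl)oxy]methyl}-8-methylnonane-1,3-diol
Conditions: 30% aq. H2O2, KF, KHCO3, THF/MeOH (1:1), rt
Reagents that add atoms: hydrogen peroxide, OO
Why: Tamao oxidation, in which fluoride and bicarbonate make the alkoxysilane hypervalent, hydroperoxide adds to silicon and C13' migrates from silicon to oxygen with retention, which frees the C12 and C13' hydroxyl groups of the syn diol without touching C13, while the weakly basic medium leaves the hindered bromide in place.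

**Step 11**
Reactants: 17 diol
Product: 18 (2R,3R,8R)-9-bromo-1,3-bis[(tert-butyldimethylsilyl)oxy]-2-{[(4-methoxybenzyl)oxy]methyl}-8-methylnonane
Conditions: TBSOTf (2.5 equiv), 2,6-lutidine, CH2Cl2, 0 °C
Reagents that add atoms: tert-butyldimethylsilyl triflate, CC(C)(C)[Si](C)(C)OS(=O)(=O)C(F)(F)F
Why: Silyl triflate and 2,6-lutidine silylate the primary and the hindered secondary hydroxyl group in one operation, which fixes the distinction between the C13' arm (silyl ether) and the C14 arm (PMB ether) on which the C13 configuration rests.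

**Step 12**
Reactants: 18 bromide
Product: 19 (2R,3R,8R)-1,3-bis[(tert-butyldimethylsilyl)oxy]-9-iodo-2-{[(4-methoxybenzyl)oxy]methyl}-8-methylnonane
Conditions: NaI, acetone, reflux
Reagents that add atoms: sodium iodide, [Na+].[I-]
Why: Finkelstein reaction, in which precipitation of NaBr from acetone drives the SN2 exchange at C6 and supplies the iodide needed for a clean lithium–iodine exchange.

**Step 13**
Reactants: 20 pent-3-yn-2-one
Product: 21 (R)-pent-3-yn-2-ol
Conditions: RuCl[(R,R)-TsDPEN](p-cymene) (0.5 mol %), KOH (1 mol %), i-PrOH, rt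
Reagents that add atoms: none
Why: Noyori asymmetric transfer hydrogenation of an alkynyl methyl ketone, in which the (R,R)-catalyst transfers hydride from 2-propanol to the face that gives the (R)-propargylic alcohol and does not reduce the alkyne.

**Step 14**
Reactants: 21 (R)-pent-3-yn-2-ol
Product: 23 (2R,3Z)-4-iodopent-3-en-2-ol, via cyclic sodium vinylalanate 22 (not isolated)
Conditions: NaAlH2(OCH2CH2OMe)2, THF, 0 °C to rt; then I2, THF, −78 °C to 0 °C; H2O
Reagents that add atoms: sodium bis(2-methoxyethoxy)aluminium dihydride, [Na+].COCCO[AlH2-]OCCOC; iodine, [I][I]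
Why: Hydroxyl-directed trans-hydroalumination of the propargylic alcohol places aluminium on the distal alkyne carbon within a five-membered alanate, and iodinolysis with retention gives the Z iodide in which iodine (the later C6) is cis to the carbinol carbon C3.

**Step 15**
Reactants: 19 iodide; 23 (2R,3Z)-4-iodopent-3-en-2-ol
Product: 26 (2R,3Z,6R,11R,12R)-11,13-bis[(tert-butyldimethylsilyl)oxy]-12-{[(4-methoxybenzyl)oxy]methyl}-4,6-dimethyltridec-3-en-2-ol, via primary alkyllithium 24 (not isolated), via lithium B-alkyl-B-methoxy-9-BBN borate 25 (not isolated)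
Conditions: 19, t-BuLi (2.1 equiv), Et2O, −78 °C; B-methoxy-9-BBN, THF, −78 °C to rt; then 23, PdCl2(dppf) (5 mol %), K3PO4 (3 M aq.), DMF, rt
Reagents that add atoms: tert-butyllithium, [Li]C(C)(C)C; B-methoxy-9-borabicyclo[3.3.1]nonane, COB1C2CCCC1CCC2
Why: B-alkyl Suzuki–Miyaura coupling in its 9-methoxy-9-BBN variant, in which lithium–iodine exchange and trapping on boron give a borate ready for transmetallation and the alkenyl iodide couples with retention, so C5–C6 is formed with the 4Z geometry and the free hydroxyl group is tolerated.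

**Step 16**
Reactants: 26 (3R,4Z)-allylic alcohol
Product: 27 threo epoxy alcohol, (3R,4S,5R,7R,12R,13R) by target locants, C3 and C6 cis on the oxirane
Conditions: m-CPBA, CH2Cl2, −10 °C to 0 °C; aq. NaHCO3 wash
Reagents that add atoms: 3-chloroperoxybenzoic acid, OOC(=O)c1cccc(Cl)c1
Why: Hydroxyl-directed Prilezhaev epoxidation, in which A(1,3) strain with the cis C6 methylene holds the C3–H bond in the alkene plane, the hydrogen-bonded peracid attacks the face on which the (3R)-hydroxyl group then lies, and syn addition to the 4Z alkene gives the threo epoxy alcohol with 4S,5R.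

**Step 17**
Reactants: 27 epoxy alcohol
Product: 28 epoxy methyl ketone (C3 ketone; spatial arrangement at C4 and C5 unchanged, C4 becomes R by priority change)
Conditions: n-Pr4NRuO4 (5 mol %), NMO, 4 Å MS, CH2Cl2, rt
Reagents that add atoms: none
Why: Ley–Griffith oxidation turns the secondary alcohol into the methyl ketone under neutral conditions that spare the oxirane, removing the C3 centre once it has done its work.

**Step 18**
Reactants: 29 2-(diethoxyphosphoryl)acetic acid; 30 2-(trimethylsilyl)ethanol
Product: 31 2-(trimethylsilyl)ethyl 2-(diethoxyphosphoryl)acetate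
Conditions: DCC, DMAP (cat.), CH2Cl2, 0 °C to rt
Reagents that add atoms: none
Why: Steglich esterification joins acid and alcohol at room temperature and gives an ester that fluoride will cleave together with the silyl ethers.

**Step 19**
Reactants: 28 epoxy methyl ketone; 31 phosphonate
Product: 33 2-(trimethylsilyl)ethyl (2E)-epoxy enoate (4S,5R,7R,12R,13R; O12 and O13' as TBS ethers, O14 as PMB ether), via sodium phosphonate 32 (not isolated)
Conditions: 31, NaH, THF, 0 °C; then 28, 0 °C to rt
Reagents that add atoms: sodium hydride, [Na+].[H-]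
Why: Horner–Wadsworth–Emmons olefination, in which reversible addition of the stabilised phosphonate anion to the activated α-oxygenated ketone and elimination through the less crowded oxaphosphetane place the ester trans to the trisubstituted oxiranyl group, the larger flank of the ketone, which gives 2E, and the weakly basic anion does not epimerise C4.

**Step 20**
Reactants: 33 epoxy enoate
Product: 34 C14 primary alcohol (PMB removed, all else unchanged)
Conditions: DDQ, CH2Cl2/pH 7 phosphate buffer (10:1), 0 °C
Reagents that add atoms: none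
Why: Oxidative cleavage of the electron-rich PMB ether with DDQ in buffered wet dichloromethane is neutral, so oxirane, enoate and silyl groups persist and no base is present that could move the silyl group from O13' to O14 and thereby scramble C13.

**Step 21**
Reactants: 34 C14 alcohol
Product: 36 C14 carboxylic acid (13R), via C14 aldehyde 35 (not isolated)
Conditions: TEMPO (0.2 equiv), PhI(OAc)2 (2.5 equiv), MeCN/H2O (1:1), rt
Reagents that add atoms: water, O
Why: Oxoammonium oxidation (TEMPO with PhI(OAc)2 in aqueous acetonitrile) takes the primary alcohol through the hydrated aldehyde to the acid in one flask under mildly acidic conditions, in which C13 is not enolised and β-elimination of silanol is not triggered.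

**Step 22**
Reactants: 36 C14 acid
Product: 37 (2E)-3-[(2S,3R)-3-{(2R,7R,8R)-8-carboxy-7,9-dihydroxy-2-methylnonyl}-3-methyloxiran-2-yl]but-2-enoic acid (target)
Conditions: n-Bu4NF (6 equiv), THF, 0 °C to rt; aq. NH4Cl, pH adjusted to 4, reversed-phase chromatography
Reagents that add atoms: none
Why: Fluoride cleaves both silyl ethers and, by β-elimination of ethene and Me3SiF, the 2-(trimethylsilyl)ethyl ester in one operation, the C14 carboxylate present from the start protects C13 against deprotonation, and the E geometry keeps the C1 carboxylate away from the oxirane.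

**Compound list**

1 | (R)-3-bromo-2-methylpropan-1-ol | BrC[C@H](C)CO | starting material
2 | (R)-3-bromo-2-methylpropyl trifluoromethanesulfonate | BrC[C@H](C)COS(=O)(=O)C(F)(F)F | intermediate
3 | 5-bromopent-1-ene | C=CCCCBr | starting material
4 | pent-4-enylmagnesium bromide | C=CCCC[Mg]Br | intermediate
5 | (R)-8-bromo-7-methyloct-1-ene | BrC[C@H](C)CCCCC=C | intermediate
6 | 3-[(5R)-6-bromo-5-methylhexyl]-1,2,4-trioxolane | BrC[C@H](C)CCCCC1OCOO1 | intermediate
7 | (R)-7-bromo-6-methylheptanal | BrC[C@H](C)CCCCC=O | intermediate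
8 | 2-bromoprop-2-en-1-ol | OCC(Br)=C | starting material
9 | 1-{[(2-bromoprop-2-en-1-yl)oxy]methyl}-4-methoxybenzene | C=C(Br)COCc1ccc(OC)cc1 | intermediate
10 | {3-[(4-methoxybenzyl)oxy]prop-1-en-2-yl}lithium | [Li]C(=C)COCc1ccc(OC)cc1 | intermediate
11 | (3RS,8R)-9-bromo-2-{[(4-methoxybenzyl)oxy]methyl}-8-methylnon-1-en-3-ol | BrC[C@H](C)CCCCC(O)C(=C)COCc1ccc(OC)cc1 | intermediate
12 | (R)-9-bromo-2-{[(4-methoxybenzyl)oxy]methyl}-8-methylnon-1-en-3-one | BrC[C@H](C)CCCCC(=O)C(=C)COCc1ccc(OC)cc1 | intermediate
13 | (3R,8R)-9-bromo-2-{[(4-methoxybenzyl)oxy]methyl}-8-methylnon-1-en-3-ol | BrC[C@H](C)CCCC[C@@H](O)C(=C)COCc1ccc(OC)cc1 | intermediate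
14 | 1,1,3,3-tetramethyldisilazane | C[SiH](C)N[SiH](C)C | starting material
15 | dimethylsilyl ether of 13 | BrC[C@H](C)CCCC[C@@H](O[SiH](C)C)C(=C)COCc1ccc(OC)cc1 | intermediate
16 | (4S,5R)-5-[(5R)-6-bromo-5-methylhexyl]-4-{[(4-methoxybenzyl)oxy]methyl}-2,2-dimethyl-1,2-oxasilolane | BrC[C@H](C)CCCC[C@H]1O[Si](C)(C)C[C@H]1COCc2ccc(OC)cc2 | intermediate
17 | (2S,3R,8R)-9-bromo-2-{[(4-methoxybenzyl)oxy]methyl}-8-methylnonane-1,3-diol | BrC[C@H](C)CCCC[C@@H](O)[C@@H](CO)COCc1ccc(OC)cc1 | intermediate
18 | (2R,3R,8R)-9-bromo-1,3-bis[(tert-butyldimethylsilyl)oxy]-2-{[(4-methoxybenzyl)oxy]methyl}-8-methylnonane | BrC[C@H](C)CCCC[C@@H](O[Si](C)(C)C(C)(C)C)[C@@H](CO[Si](C)(C)C(C)(C)C)COCc1ccc(OC)cc1 | intermediate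
19 | (2R,3R,8R)-1,3-bis[(tert-butyldimethylsilyl)oxy]-9-iodo-2-{[(4-methoxybenzyl)oxy]methyl}-8-methylnonane | IC[C@H](C)CCCC[C@@H](O[Si](C)(C)C(C)(C)C)[C@@H](CO[Si](C)(C)C(C)(C)C)COCc1ccc(OC)cc1 | intermediate
20 | pent-3-yn-2-one | CC#CC(C)=O | starting material
21 | (R)-pent-3-yn-2-ol | C[C@@H](O)C#CC | intermediate
22 | sodium cyclic vinylalanate from 21 | [Na+].C[C@H]1O[Al-](OCCOC)(OCCOC)C(C)=C1 | intermediate
23 | (2R,3Z)-4-iodopent-3-en-2-ol | C[C@@H](O)/C=C(/C)I | intermediate
24 | primary alkyllithium from 19 | [Li]C[C@H](C)CCCC[C@@H](O[Si](C)(C)C(C)(C)C)[C@@H](CO[Si](C)(C)C(C)(C)C)COCc1ccc(OC)cc1 | intermediate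
25 | lithium B-alkyl-B-methoxy-9-BBN borate | [Li+].CO[B-]1(C[C@H](C)CCCC[C@@H](O[Si](C)(C)C(C)(C)C)[C@@H](CO[Si](C)(C)C(C)(C)C)COCc3ccc(OC)cc3)C2CCCC1CCC2 | intermediate
26 | (2R,3Z,6R,11R,12R)-11,13-bis[(tert-butyldimethylsilyl)oxy]-12-{[(4-methoxybenzyl)oxy]methyl}-4,6-dimethyltridec-3-en-2-ol | C[C@@H](O)/C=C(/C)C[C@H](C)CCCC[C@@H](O[Si](C)(C)C(C)(C)C)[C@@H](CO[Si](C)(C)C(C)(C)C)COCc1ccc(OC)cc1 | intermediate
27 | threo epoxy alcohol (3R,4S,5R,7R,12R,13R) | C[C@@H](O)[C@@H]1O[C@]1(C)C[C@H](C)CCCC[C@@H](O[Si](C)(C)C(C)(C)C)[C@@H](CO[Si](C)(C)C(C)(C)C)COCc2ccc(OC)cc2 | intermediate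
28 | epoxy methyl ketone | CC(=O)[C@@H]1O[C@]1(C)C[C@H](C)CCCC[C@@H](O[Si](C)(C)C(C)(C)C)[C@@H](CO[Si](C)(C)C(C)(C)C)COCc2ccc(OC)cc2 | intermediate
29 | 2-(diethoxyphosphoryl)acetic acid | CCOP(=O)(CC(=O)O)OCC | starting material
30 | 2-(trimethylsilyl)ethanol | C[Si](C)(C)CCO | starting material
31 | 2-(trimethylsilyl)ethyl 2-(diethoxyphosphoryl)acetate | CCOP(=O)(CC(=O)OCC[Si](C)(C)C)OCC | intermediate
32 | sodium salt of 31 | [Na+].CCOP(=O)(OCC)[CH-]C(=O)OCC[Si](C)(C)C | intermediate
33 | 2-(trimethylsilyl)ethyl (2E)-epoxy enoate, O12/O13' TBS, O14 PMB | C/C(=C\C(=O)OCC[Si](C)(C)C)[C@@H]1O[C@]1(C)C[C@H](C)CCCC[C@@H](O[Si](C)(C)C(C)(C)C)[C@@H](CO[Si](C)(C)C(C)(C)C)COCc2ccc(OC)cc2 | intermediate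
34 | C14 primary alcohol | C/C(=C\C(=O)OCC[Si](C)(C)C)[C@@H]1O[C@]1(C)C[C@H](C)CCCC[C@@H](O[Si](C)(C)C(C)(C)C)[C@@H](CO[Si](C)(C)C(C)(C)C)CO | intermediate
35 | C14 aldehyde | C/C(=C\C(=O)OCC[Si](C)(C)C)[C@@H]1O[C@]1(C)C[C@H](C)CCCC[C@@H](O[Si](C)(C)C(C)(C)C)[C@@H](CO[Si](C)(C)C(C)(C)C)C=O | intermediate
36 | C14 carboxylic acid | C/C(=C\C(=O)OCC[Si](C)(C)C)[C@@H]1O[C@]1(C)C[C@H](C)CCCC[C@@H](O[Si](C)(C)C(C)(C)C)[C@@H](CO[Si](C)(C)C(C)(C)C)C(=O)O | intermediate
37 | (2E)-3-[(2S,3R)-3-{(2R,7R,8R)-8-carboxy-7,9-dihydroxy-2-methylnonyl}-3-methyloxiran-2-yl]but-2-enoic acid | C/C(=C\C(=O)O)[C@@H]1O[C@]1(C)C[C@H](C)CCCC[C@@H](O)[C@@H](CO)C(=O)O | target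

**Step count**

Total step count: 22. Longest linear sequence: 18 steps (1 to 37 through steps 1–3, 5–12, 15–17 and 19–22).

**Steps most likely to fail**

**Step 9.** Facial selectivity at C13 may erode, because the C11 chain is unbranched and differs less from hydrogen than the branched groups for which this cyclisation is most selective. Platinum may also move the alkene towards the enol ether before it is captured.

The fallback sets out from 13 and comes back at 18. It gives up the tether for an intermolecular, catalyst-controlled hydroboration. Alcohol 13 is silylated with TBSOTf and 2,6-lutidine to the C12 tert-butyldimethylsilyl ether F1. Catecholborane with RhCl(PPh3)3, followed by buffered H2O2, converts it into the syn C13' primary alcohol F2. This is the sense known for rhodium-catalysed hydroboration of 1,1-disubstituted allylic silyl ethers. TBSCl and imidazole then give 18.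

**Step 19.** E selectivity may be incomplete, addition to a ketone flanked by a crowded oxirane may be sluggish, and the oxirane may open under base on long exposure.

The fallback sets out from 23 and 25 and comes back at 33. It fixes the C2=C3 geometry on a small building block and makes the oxirane last under reagent control.
- Alcohol 23 is oxidised with MnO2 to (Z)-4-iodopent-3-en-2-one F3.
- Olefination with 32 gives 2-(trimethylsilyl)ethyl (2E,4Z)-5-iodo-3-methylhexa-2,4-dienoate F4, from which the 2Z isomer is removed by chromatography before any advanced material is committed.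
- Coupling with borate 25 under the conditions of step 15 gives the fully protected (2E,4Z)-dienoate F5.
- Shi epoxidation with the L-fructose-derived ketone (the enantiomer of the usual D-fructose-derived catalyst) and KHSO5 attacks the electron-richer C4=C5 bond and should give 33.

**Step 2.** Discrimination between the two leaving groups may be lost, and the triflate may decay before it couples.

The fallback sets out from 4 and comes back at 5. It exchanges the roles of the two ends of the C6–C8 block, so that only one leaving group is present during the coupling. The enantiomeric building block (S)-3-bromo-2-methylpropan-1-ol F6, also purchased, is treated with an excess of 4 and Li2CuCl4. The first equivalent forms the magnesium alkoxide and the second couples at the bromide to give (R)-2-methyloct-7-en-1-ol F7. An Appel reaction (CBr4, PPh3) then gives 5.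

**Further compounds**

F1 | step 9 | (3R,8R)-9-bromo-3-[(tert-butyldimethylsilyl)oxy]-2-{[(4-methoxybenzyl)oxy]methyl}-8-methylnon-1-ene | BrC[C@H](C)CCCC[C@@H](O[Si](C)(C)C(C)(C)C)C(=C)COCc1ccc(OC)cc1
F2 | step 9 | (2S,3R,8R)-9-bromo-3-[(tert-butyldimethylsilyl)oxy]-2-{[(4-methoxybenzyl)oxy]methyl}-8-methylnonan-1-ol | BrC[C@H](C)CCCC[C@@H](O[Si](C)(C)C(C)(C)C)[C@@H](CO)COCc1ccc(OC)cc1
F3 | step 19 | (Z)-4-iodopent-3-en-2-one | CC(=O)/C=C(/C)I
F4 | step 19 | 2-(trimethylsilyl)ethyl (2E,4Z)-5-iodo-3-methylhexa-2,4-dienoate | C/C(=C\C(=O)OCC[Si](C)(C)C)/C=C(/C)I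
F5 | step 19 | 2-(trimethylsilyl)ethyl (2E,4Z,7R,12R,13R)-dienoate, O12/O13' TBS, O14 PMB | C/C(=C\C(=O)OCC[Si](C)(C)C)/C=C(/C)C[C@H](C)CCCC[C@@H](O[Si](C)(C)C(C)(C)C)[C@@H](CO[Si](C)(C)C(C)(C)C)COCc1ccc(OC)cc1
F6 | step 2 | (S)-3-bromo-2-methylpropan-1-ol (purchased) | OC[C@H](C)CBr
F7 | step 2 | (R)-2-methyloct-7-en-1-ol | OC[C@H](C)CCCCC=C
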